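**Retrosynthetic overview** (dihydrobenzofuran numbering: O1, C2, C3, C3a, C4–C7, C7a)

- The target is cut last at C7–C(=O): C7, the arene CH between O1 and the C6 methoxy group, is lithiated and acylated with the silylated Weinreb amide of (E)-4-hydroxycinnamic acid, then all silyl groups are removed.
- The C2 side chain CMe2OH is traced back to a C2 ethyl ester (double methyl Grignard addition).
- The strategy rests on C2, the sole stereocentre and the only atom of the five-membered ring bonded to both O1 and C3. The ring is therefore opened at O1–C2 and C2–C3 into an ortho-quinone methide (O1, C7a, C3a, C3) and a one-carbon ester-bearing sulfonium ylide: a formal [4+1] annulation.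
- The quinone methide comes from a 2-(tosylmethyl)phenol made from 2,4,6-trihydroxybenzaldehyde, whose two equivalent ortho hydroxyls remove any regiochemical choice. The ylide comes from a C2-symmetric thiolanium salt made from enantiopure hexane-2,5-diol and ethyl bromoacetate.
- Ring order: the benzene ring is purchased; the dihydrofuran ring is the only ring formed (step 8).

Key step: step 8

The enantiomer of the thiolanium salt that favours closure to the (2S)-ester is assigned by a first trial. Either salt comes from the corresponding enantiomer of hexane-2,5-diol, and nothing else in the route changes.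

**Step 1**
Reactants: 1 2,4,6-trihydroxybenzaldehyde
Product: 2 2,6-dihydroxy-4-methoxybenzaldehyde
Conditions: Me2SO4 (1.0 equiv), K2CO3 (1.0 equiv), acetone, rt
Reagents that add atoms: dimethyl sulfate, COS(=O)(=O)OC
Why: Williamson O-methylation, in which the 2- and 6-hydroxyls are held in hydrogen bonds to the formyl oxygen, so the para 4-OH (most acidic, only free phenoxide with one equivalent of base) should be methylated selectively.

**Step 2**
Reactants: 2 2,6-dihydroxy-4-methoxybenzaldehyde
Product: 3 2-hydroxy-4-methoxy-6-(triisopropylsilyloxy)benzaldehyde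
Conditions: TIPSCl (1.05 equiv), imidazole (2.5 equiv), DMF, 0 °C → rt
Reagents that add atoms: chlorotriisopropylsilane, CC(C)[Si](Cl)(C(C)C)C(C)C
Why: Silyl ether formation on one of two equivalent hydroxyls, after which the remaining hydroxyl is the sole hydrogen-bond donor to the aldehyde and is much less reactive, so one equivalent of silyl chloride should stop at the mono-ether.

**Step 3**
Reactants: 3 2-hydroxy-4-methoxy-6-(triisopropylsilyloxy)benzaldehyde
Product: 4 2-(hydroxymethyl)-5-methoxy-3-(triisopropylsilyloxy)phenol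
Conditions: NaBH4, THF/MeOH, −10 °C; pH 7 buffer quench
Reagents that add atoms: none
Why: Borohydride reduction of the aldehyde to the benzylic alcohol, run cold with a neutral quench so that the electron-rich salicyl alcohol neither ionises nor suffers silyl migration.

**Step 4**
Reactants: 4 2-(hydroxymethyl)-5-methoxy-3-(triisopropylsilyloxy)phenol
Product: 5 5-methoxy-2-[(4-methylphenyl)sulfonylmethyl]-3-(triisopropylsilyloxy)phenol
Conditions: p-TolSO2H (2 equiv), CH2Cl2, 0 °C → rt
Reagents that add atoms: p-toluenesulfinic acid, Cc1ccc(cc1)S(=O)O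
Why: Acid-promoted benzylic substitution (SN1 through the ortho-hydroxybenzyl cation), in which the sulfinic acid ionises the electron-rich alcohol and excess sulfinate traps the cation at sulfur to give the sulfone.

**Step 5**
Reactants: 6 hexane-2,5-diol (C2-symmetric isomer)
Product: 7 hexane-2,5-diyl dimethanesulfonate (C2-symmetric isomer)
Conditions: MsCl (2.4 equiv), Et3N (3 equiv), CH2Cl2, −20 → 0 °C
Reagents that add atoms: methanesulfonyl chloride, CS(=O)(=O)Cl
Why: Mesylation takes place at oxygen, so both carbinol stereocentres are retained.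

**Step 6**
Reactants: 7 hexane-2,5-diyl dimethanesulfonate (C2-symmetric isomer)
Product: 8 trans-2,5-dimethylthiolane
Conditions: Na2S·9H2O (1.2 equiv), DMSO, rt; distillation
Reagents that add atoms: sodium sulfide, [Na+].[Na+].[S-2]
Why: Double SN2 thioetherification (the second displacement a 5-exo-tet closure) inverts both carbons, turning the dimesylate into the C2-symmetric trans-thiolane.

**Step 7**
Reactants: 8 trans-2,5-dimethylthiolane; 9 ethyl bromoacetate
Product: 10 trans-1-(2-ethoxy-2-oxoethyl)-2,5-dimethylthiolan-1-ium bromide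
Conditions: acetone (concentrated), rt, 2–4 d; salt collected by filtration
Reagents that add atoms: none
Why: SN2 S-alkylation of the sulfide by the α-bromo ester (sulfonium salt formation), which gives one salt with non-stereogenic sulfur because the two lone pairs of the C2-symmetric sulfide are homotopic.

**Step 8**
Reactants: 5 5-methoxy-2-[(4-methylphenyl)sulfonylmethyl]-3-(triisopropylsilyloxy)phenol; 10 trans-1-(2-ethoxy-2-oxoethyl)-2,5-dimethylthiolan-1-ium bromide
Product: 14 ethyl (2S)-6-methoxy-4-(triisopropylsilyloxy)-2,3-dihydro-1-benzofuran-2-carboxylate, via ortho-quinone methide 11 (not isolated), via sulfonium ylide 12 (not isolated), via betaine 13 (not isolated)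
Conditions: 10 (1.5 equiv, the enantiomer that gives the (2S)-ester), Cs2CO3 (2.5 equiv), CH2Cl2, −20 → 0 °C, slow addition of 5
Reagents that add atoms: none
Why: Proposed new method: carbonate deprotonates the phenol of 5, which expels p-toluenesulfinate to give ortho-quinone methide 11, and also converts 10 into ester-stabilised ylide 12, whose carbon adds to the exocyclic CH2 of 11 with re-aromatisation (C2–C3 bond) to give phenoxide–sulfonium betaine 13, in which the phenoxide then displaces the thiolane at C2 (O1–C2 bond). The closest known reaction type is the [4+1] annulation of in situ generated ortho-quinone methides with stabilised sulfonium or ammonium ylides, where stereocontrol has been shown for 2,3-disubstituted dihydrobenzofurans but not for a product whose only stereocentre is C2. The dihydrofuran ring closes by 5-exo-tet SN2 displacement with inversion at C2. C2 is set in that closure and not in the C–C bond formation: its proton in 13 lies between an ester and a sulfonium group, so the two betaine epimers should interconvert by reversible deprotonation (and by reversible Michael addition), while the C2-symmetric thiolanium leaving group, with a methyl group on each carbon flanking sulfur, should make one of the two diastereomeric closures faster (Curtin–Hammett situation). The step therefore needs enantioselectivity only, because the methide terminus is an unsubstituted CH2 and the arene offers a single phenoxide, and it needs trapping of 11 by 12 to outrun self-condensation of 11, which slow release of 11 by a heterogeneous base at low temperature in the presence of excess ylide should secure. Sulfur in 10 is not stereogenic, so a single ylide is present and the sulfide should be recoverable.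

**Step 9**
Reactants: 14 ethyl (2S)-6-methoxy-4-(triisopropylsilyloxy)-2,3-dihydro-1-benzofuran-2-carboxylate
Product: 16 2-[(2S)-6-methoxy-4-(triisopropylsilyloxy)-2,3-dihydro-1-benzofuran-2-yl]propan-2-ol, via methyl ketone 15 (not isolated)
Conditions: MeMgBr (3.5 equiv), THF, −78 → 0 °C; aq NH4Cl
Reagents that add atoms: methylmagnesium bromide, C[Mg]Br
Why: Double Grignard addition to the ester through ketone 15, where addition to the chelating α-aryloxy carbonyl at low temperature should outrun enolisation, so C2 keeps its configuration (the descriptor stays S).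

**Step 10**
Reactants: 16 2-[(2S)-6-methoxy-4-(triisopropylsilyloxy)-2,3-dihydro-1-benzofuran-2-yl]propan-2-ol
Product: 17 triethyl({2-[(2S)-6-methoxy-4-(triisopropylsilyloxy)-2,3-dihydro-1-benzofuran-2-yl]propan-2-yl}oxy)silane
Conditions: TESOTf (1.3 equiv), 2,6-lutidine (2 equiv), CH2Cl2, −78 → 0 °C
Reagents that add atoms: triethylsilyl trifluoromethanesulfonate, CC[Si](CC)(CC)OS(=O)(=O)C(F)(F)F
Why: Silylation of the hindered tertiary alcohol with a silyl triflate and a hindered pyridine base removes the only acidic proton before the metalation.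

**Step 11**
Reactants: 18 (E)-4-hydroxycinnamic acid
Product: 19 (2E)-3-(4-hydroxyphenyl)-N-methoxy-N-methylprop-2-enamide
Conditions: MeNHOMe·HCl (1.2 equiv), EDC·HCl (1.2 equiv), HOBt (0.2 equiv), Et3N (2.4 equiv), CH2Cl2/DMF, 0 °C → rt
Reagents that add atoms: N,O-dimethylhydroxylamine hydrochloride, CNOC.Cl
Why: Carbodiimide amide coupling (Weinreb amide formation), in which the amine is far more nucleophilic than the phenol, so the free phenol is tolerated and the E-alkene is untouched.

**Step 12**
Reactants: 19 (2E)-3-(4-hydroxyphenyl)-N-methoxy-N-methylprop-2-enamide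
Product: 20 (2E)-3-[4-(tert-butyldimethylsilyloxy)phenyl]-N-methoxy-N-methylprop-2-enamide
Conditions: TBSCl (1.2 equiv), imidazole (2.5 equiv), DMF, rt
Reagents that add atoms: tert-butyldimethylsilyl chloride, CC(C)(C)[Si](C)(C)Cl
Why: Silyl ether formation on the phenol removes the acidic proton that would quench the aryllithium of step 13.

**Step 13**
Reactants: 17 triethyl({2-[(2S)-6-methoxy-4-(triisopropylsilyloxy)-2,3-dihydro-1-benzofuran-2-yl]propan-2-yl}oxy)silane; 20 (2E)-3-[4-(tert-butyldimethylsilyloxy)phenyl]-N-methoxy-N-methylprop-2-enamide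
Product: 23 (2E)-3-[4-(tert-butyldimethylsilyloxy)phenyl]-1-[(2S)-6-methoxy-2-[2-(triethylsilyloxy)propan-2-yl]-4-(triisopropylsilyloxy)-2,3-dihydro-1-benzofuran-7-yl]prop-2-en-1-one, via aryllithium 21 (not isolated), via lithium hemiaminal adduct 22 (not isolated)
Conditions: n-BuLi (1.15 equiv), TMEDA (1.2 equiv), Et2O, 0 °C; then 20 (1.3 equiv), THF, −78 → 0 °C; aq NH4Cl
Reagents that add atoms: none
Why: Directed ortho-metalation followed by Weinreb ketone synthesis, in which C7–H lies between two coordinating ether oxygens (O1 and the C6 methoxy) whereas C5–H is shielded by the bulky, poorly coordinating OTIPS group, so lithiation should give 21, which adds 1,2 to amide 20 to give chelated adduct 22 that releases the E-enone only on aqueous work-up.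

**Step 14**
Reactants: 23 (2E)-3-[4-(tert-butyldimethylsilyloxy)phenyl]-1-[(2S)-6-methoxy-2-[2-(triethylsilyloxy)propan-2-yl]-4-(triisopropylsilyloxy)-2,3-dihydro-1-benzofuran-7-yl]prop-2-en-1-one
Product: 24 (2E)-1-[(2S)-4-hydroxy-2-(2-hydroxypropan-2-yl)-6-methoxy-2,3-dihydro-1-benzofuran-7-yl]-3-(4-hydroxyphenyl)prop-2-en-1-one (CNP0103650.1)
Conditions: TBAF (4 equiv), AcOH (4 equiv), THF, 0 °C → rt
Reagents that add atoms: none
Why: Fluoride-mediated cleavage of the three silyl ethers (two aryl, one tertiary alkyl) in acetic-acid-buffered medium, where the enone has no ortho-hydroxyl that could close to a flavanone and C2 is not involved.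

**Compound list**

1 | 2,4,6-trihydroxybenzaldehyde | O=Cc1c(O)cc(O)cc1O | starting material
2 | 2,6-dihydroxy-4-methoxybenzaldehyde | COc1cc(O)c(C=O)c(O)c1 | intermediate
3 | 2-hydroxy-4-methoxy-6-(triisopropylsilyloxy)benzaldehyde | COc1cc(O)c(C=O)c(O[Si](C(C)C)(C(C)C)C(C)C)c1 | intermediate
4 | 2-(hydroxymethyl)-5-methoxy-3-(triisopropylsilyloxy)phenol | COc1cc(O)c(CO)c(O[Si](C(C)C)(C(C)C)C(C)C)c1 | intermediate
5 | 5-methoxy-2-[(4-methylphenyl)sulfonylmethyl]-3-(triisopropylsilyloxy)phenol | COc1cc(O)c(CS(=O)(=O)c2ccc(C)cc2)c(O[Si](C(C)C)(C(C)C)C(C)C)c1 | intermediate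
6 | hexane-2,5-diol (C2-symmetric isomer, one enantiomer; hand of 6–8, 10, 12 and 13 not drawn) | CC(O)CCC(C)O | starting material
7 | hexane-2,5-diyl dimethanesulfonate (C2-symmetric isomer) | CC(OS(C)(=O)=O)CCC(C)OS(C)(=O)=O | intermediate
8 | trans-2,5-dimethylthiolane | CC1CCC(C)S1 | intermediate
9 | ethyl bromoacetate | CCOC(=O)CBr | starting material
10 | trans-1-(2-ethoxy-2-oxoethyl)-2,5-dimethylthiolan-1-ium bromide | CC1CCC(C)[S+]1CC(=O)OCC.[Br-] | intermediate
11 | 3-methoxy-6-methylidene-5-(triisopropylsilyloxy)cyclohexa-2,4-dien-1-one (ortho-quinone methide) | C=C1C(=O)C=C(OC)C=C1O[Si](C(C)C)(C(C)C)C(C)C | intermediate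
12 | 2-ethoxy-1-(trans-2,5-dimethylthiolan-1-ium-1-yl)-2-oxoethan-1-ide (sulfonium ylide) | CCOC(=O)[CH-][S+]1C(C)CCC1C | intermediate
13 | 2-[3-ethoxy-2-(trans-2,5-dimethylthiolan-1-ium-1-yl)-3-oxopropyl]-5-methoxy-3-(triisopropylsilyloxy)phenolate (betaine, interconverting epimers at the ester-bearing carbon) | CCOC(=O)C(Cc1c([O-])cc(OC)cc1O[Si](C(C)C)(C(C)C)C(C)C)[S+]1C(C)CCC1C | intermediate
14 | ethyl (2S)-6-methoxy-4-(triisopropylsilyloxy)-2,3-dihydro-1-benzofuran-2-carboxylate | COc1cc(O[Si](C(C)C)(C(C)C)C(C)C)c2c(c1)O[C@H](C(=O)OCC)C2 | intermediate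
15 | 1-[(2S)-6-methoxy-4-(triisopropylsilyloxy)-2,3-dihydro-1-benzofuran-2-yl]ethan-1-one | COc1cc(O[Si](C(C)C)(C(C)C)C(C)C)c2c(c1)O[C@H](C(C)=O)C2 | intermediate
16 | 2-[(2S)-6-methoxy-4-(triisopropylsilyloxy)-2,3-dihydro-1-benzofuran-2-yl]propan-2-ol | COc1cc(O[Si](C(C)C)(C(C)C)C(C)C)c2c(c1)O[C@H](C(C)(C)O)C2 | intermediate
17 | triethyl({2-[(2S)-6-methoxy-4-(triisopropylsilyloxy)-2,3-dihydro-1-benzofuran-2-yl]propan-2-yl}oxy)silane | COc1cc(O[Si](C(C)C)(C(C)C)C(C)C)c2c(c1)O[C@H](C(C)(C)O[Si](CC)(CC)CC)C2 | intermediate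
18 | (E)-4-hydroxycinnamic acid | O=C(O)/C=C/c1ccc(O)cc1 | starting material
19 | (2E)-3-(4-hydroxyphenyl)-N-methoxy-N-methylprop-2-enamide | CON(C)C(=O)/C=C/c1ccc(O)cc1 | intermediate
20 | (2E)-3-[4-(tert-butyldimethylsilyloxy)phenyl]-N-methoxy-N-methylprop-2-enamide | CON(C)C(=O)/C=C/c1ccc(O[Si](C)(C)C(C)(C)C)cc1 | intermediate
21 | [(2S)-6-methoxy-2-[2-(triethylsilyloxy)propan-2-yl]-4-(triisopropylsilyloxy)-2,3-dihydro-1-benzofuran-7-yl]lithium | [Li]c1c(OC)cc(O[Si](C(C)C)(C(C)C)C(C)C)c2c1O[C@H](C(C)(C)O[Si](CC)(CC)CC)C2 | intermediate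
22 | lithium (2E)-3-[4-(tert-butyldimethylsilyloxy)phenyl]-1-[methoxy(methyl)amino]-1-[(2S)-6-methoxy-2-[2-(triethylsilyloxy)propan-2-yl]-4-(triisopropylsilyloxy)-2,3-dihydro-1-benzofuran-7-yl]prop-2-en-1-olate | [Li]OC(N(C)OC)(/C=C/c1ccc(O[Si](C)(C)C(C)(C)C)cc1)c1c(OC)cc(O[Si](C(C)C)(C(C)C)C(C)C)c2c1O[C@H](C(C)(C)O[Si](CC)(CC)CC)C2 | intermediate
23 | (2E)-3-[4-(tert-butyldimethylsilyloxy)phenyl]-1-[(2S)-6-methoxy-2-[2-(triethylsilyloxy)propan-2-yl]-4-(triisopropylsilyloxy)-2,3-dihydro-1-benzofuran-7-yl]prop-2-en-1-one | COc1cc(O[Si](C(C)C)(C(C)C)C(C)C)c2c(c1C(=O)/C=C/c1ccc(O[Si](C)(C)C(C)(C)C)cc1)O[C@H](C(C)(C)O[Si](CC)(CC)CC)C2 | intermediate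
24 | (2E)-1-[(2S)-4-hydroxy-2-(2-hydroxypropan-2-yl)-6-methoxy-2,3-dihydro-1-benzofuran-7-yl]-3-(4-hydroxyphenyl)prop-2-en-1-one | COc1cc(O)c2c(c1C(=O)/C=C/c1ccc(O)cc1)O[C@H](C(C)(C)O)C2 | target

**Totals**

Total step count: 14. Longest linear sequence: 9 steps (steps 1–4, 8, 9, 10, 13, 14).

**Steps most likely to fail**

1. Step 8. The quinone methide may self-condense faster than the ylide traps it, the betaine may lactonise or eliminate sulfide instead of closing, or the two diastereomeric closures may not be differentiated, so that the ester forms with poor enantiomeric purity. The fallback sets out from 5 and returns at 16, using known reactions only. Treating 5 with (2-methylprop-1-en-1-yl)magnesium bromide (2.5 equiv, THF, −78 → 0 °C) should unveil the quinone methide with the first equivalent and add the alkenyl group to its CH2 with the second. This gives 5-methoxy-2-(3-methylbut-2-en-1-yl)-3-(triisopropylsilyloxy)phenol F1. Acetylation (Ac2O, pyridine) gives 5-methoxy-2-(3-methylbut-2-en-1-yl)-3-(triisopropylsilyloxy)phenyl acetate F2. Shi asymmetric epoxidation (D-fructose-derived ketone, Oxone, K2CO3, MeCN/dimethoxymethane/H2O, 0 °C) is expected from the spiro transition-state model to give 2-{[(2R)-3,3-dimethyloxiran-2-yl]methyl}-5-methoxy-3-(triisopropylsilyloxy)phenyl acetate F3. K2CO3 in MeOH at 0 °C then removes the acetate, and the phenoxide opens the epoxide at its secondary carbon (5-exo-tet, inversion) to give (2S)-alcohol 16.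

2. Step 13. Metalation may occur at C5 (followed by silyl migration from oxygen to carbon) or at the benzylic C3 with ring opening, or the hindered aryllithium may add in conjugate fashion to the cinnamoyl amide. The fallback sets out from 17 (and 20) and returns at 23. Electrophilic bromination of 17 (NBS, MeCN, −20 °C) should go to C7, because C5 is shielded by the OTIPS group. This gives ({2-[(2S)-7-bromo-6-methoxy-4-(triisopropylsilyloxy)-2,3-dihydro-1-benzofuran-2-yl]propan-2-yl}oxy)triethylsilane F4, in which the halogen fixes the site of metalation. Separately, DIBAL-H reduction of 20 (THF, −78 °C) gives (2E)-3-[4-(tert-butyldimethylsilyloxy)phenyl]prop-2-enal F5. Bromine–lithium exchange on F4 (t-BuLi, THF, −78 °C) and 1,2-addition to F5 give the allylic alcohol (2E)-3-[4-(tert-butyldimethylsilyloxy)phenyl]-1-[(2S)-6-methoxy-2-[2-(triethylsilyloxy)propan-2-yl]-4-(triisopropylsilyloxy)-2,3-dihydro-1-benzofuran-7-yl]prop-2-en-1-ol F6 (both carbinol epimers). MnO2 in CH2Cl2 oxidises F6 to enone 23.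

3. Step 4 (with the labile alcohol of step 3). The very electron-rich hydroxybenzyl cation may alkylate another arene (diarylmethane formation) in competition with sulfinate capture, or the salicyl alcohol may decompose on isolation. The fallback sets out from 3 and returns at 5, avoiding both the free benzylic alcohol and acid. Reductive amination of 3 (Me2NH, NaBH(OAc)3, 1,2-dichloroethane) gives the Mannich base 2-[(dimethylamino)methyl]-5-methoxy-3-(triisopropylsilyloxy)phenol F7. N-Methylation (MeI, MeCN, rt) gives {[2-hydroxy-4-methoxy-6-(triisopropylsilyloxy)phenyl]methyl}trimethylazanium iodide F8. Warming F8 with sodium p-toluenesulfinate (3 equiv, DMF, 60 °C) expels trimethylamine through the quinone methide, and sulfinate adds at sulfur to give 5.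

**Further compounds**

F1 | step 8 | 5-methoxy-2-(3-methylbut-2-en-1-yl)-3-(triisopropylsilyloxy)phenol | COc1cc(O)c(CC=C(C)C)c(O[Si](C(C)C)(C(C)C)C(C)C)c1
F2 | step 8 | 5-methoxy-2-(3-methylbut-2-en-1-yl)-3-(triisopropylsilyloxy)phenyl acetate | COc1cc(OC(C)=O)c(CC=C(C)C)c(O[Si](C(C)C)(C(C)C)C(C)C)c1
F3 | step 8 | 2-{[(2R)-3,3-dimethyloxiran-2-yl]methyl}-5-methoxy-3-(triisopropylsilyloxy)phenyl acetate | COc1cc(OC(C)=O)c(C[C@H]2OC2(C)C)c(O[Si](C(C)C)(C(C)C)C(C)C)c1
F4 | step 13 | ({2-[(2S)-7-bromo-6-methoxy-4-(triisopropylsilyloxy)-2,3-dihydro-1-benzofuran-2-yl]propan-2-yl}oxy)triethylsilane | COc1cc(O[Si](C(C)C)(C(C)C)C(C)C)c2c(c1Br)O[C@H](C(C)(C)O[Si](CC)(CC)CC)C2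
F5 | step 13 | (2E)-3-[4-(tert-butyldimethylsilyloxy)phenyl]prop-2-enal | O=C/C=C/c1ccc(O[Si](C)(C)C(C)(C)C)cc1
F6 | step 13 | (2E)-3-[4-(tert-butyldimethylsilyloxy)phenyl]-1-[(2S)-6-methoxy-2-[2-(triethylsilyloxy)propan-2-yl]-4-(triisopropylsilyloxy)-2,3-dihydro-1-benzofuran-7-yl]prop-2-en-1-ol | COc1cc(O[Si](C(C)C)(C(C)C)C(C)C)c2c(c1C(O)/C=C/c1ccc(O[Si](C)(C)C(C)(C)C)cc1)O[C@H](C(C)(C)O[Si](CC)(CC)CC)C2
F7 | step 4 | 2-[(dimethylamino)methyl]-5-methoxy-3-(triisopropylsilyloxy)phenol | COc1cc(O)c(CN(C)C)c(O[Si](C(C)C)(C(C)C)C(C)C)c1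
F8 | step 4 | {[2-hydroxy-4-methoxy-6-(triisopropylsilyloxy)phenyl]methyl}trimethylazanium iodide | COc1cc(O)c(C[N+](C)(C)C)c(O[Si](C(C)C)(C(C)C)C(C)C)c1.[I-]
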